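- In a one-step world one half-life would have been enough to read a flask, so I first asked which concentration set the order of the loss of starting material. In Tuesday's run activator stood at 0.096 M against 0.040 M of starting material, 2.40 to one, which is no large excess, so I took no order from that ratio and used the early loss of starting material as a yardstick of time.

| flask | starting material | activator | capture agent | remark | time |
|---|---|---|---|---|---|
| Tuesday's | 0.040 M | 0.096 M | 0.86 mM | run made earlier |  |
| south-west | 0.040 M | 0.0960 M | 1.28 mM |  | 10 h |
| north-east | 0.060 M | 0.0960 M | 1.28 mM |  | 10 h |
| north-west | 0.10 M | 0.0960 M | 1.28 mM |  | 10 h |
| west | 0.15 M | 0.0960 M | 1.28 mM |  | 10 h |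
| east | 0.20 M | 0.0960 M | 1.28 mM |  | 10 h |

Tuesday's run (percent of the starting material charged)

| time / min | ring / % | starting material / % |
|---|---|---|
| 25.0 | 9.5 | 29.5 |
| 50.0 | 16.5 | 9.4 |
| 80.0 | 21.9 | 3.5 |
| 90.0 | 22.1 | 3.0 |
| 120 | 22.6 | 0.6 |

(readings scatter by 0.5 percentage points)

- the analysis behind the earlier runs scatters by 0.5 percentage points, standard deviation
- "hardly changes" means that all values lie within two and a half points (for a concentration: within two and a half percent of the largest)
- no earlier run changes the charge of capture agent; that part of a forecast is a guess

* [ring] at the end for south-west, north-east, north-west, west, east, in this order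
* how that number moves from the first to the last of them (hardly changes / falls, then rises / rises, then falls / rises all the way / falls all the way)

- Fastest rung: in Tuesday's run starting material had fallen to 29.5% at 25.0 min. That reading gave 14.2 min, my early half-life of starting material, a yardstick read over that first stretch of the run and not a constant of the flask.
- Middle rung: in Tuesday's run ring stood at 9.5% at that same time, although 70.5% of the starting material had gone, and it reached 21.9% at 80.0 min. So ring trailed the loss of starting material, and a step stood between them.
- Slowest rung: from 80.0 min to 120 min Tuesday's ring moved by 0.7 percentage points against a scatter of 0.5 points, so that run showed me no fall of ring, and it ended there.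
- My own reckoning: the asked 10 h held 42.3 of these early half-lives, a rough count, and from it I expected starting material to be absent at the end wherever activator lasted. I marked east, with 2.08 of starting material per activator, as the flask where that count might fail. I set no ring figure of my own.
- The forecast gave 0.0125 M, 0.017 M, 0.027 M, 0.02 M and 0.016 M, a shape that rises, then falls, and held for the high end that “activator caps conversion while faster flux favours loss”.
- The flasks gave 0.00568 M, 0.00646 M, 0.00745 M, 0.00829 M and 0.00489 M, a shape that rises, then falls, turning at 0.15 M.

    capture agent + activated form → trapped intermediate (k = 0.0130 M⁻¹ s⁻¹)
    activated form → ring (k = 8.80 × 10⁻⁴ s⁻¹)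
    starting material + activated form → open dimer (k = 0.110 M⁻¹ s⁻¹)
    ring → over-reaction product (k = 2.00 × 10⁻⁵ s⁻¹)
    starting material + activator → activated form (k = 0.00590 M⁻¹ s⁻¹)

- In south-west the half-life of ring by over-reaction was 9.6 h, 40.6 times my 14.2 min and close to the 10 h of the run; starting material was down to 0.0116% at 5.00 h, and ring went from 20.3% then to 14.2% at 10.0 h. In east the same count of 42.3 half-lives ended with 8.86% of the starting material present and activator, the limiting reagent there, at 0.236% of its own charge.

The data were generated by integration with made-up constants; noise was put on by code.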